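The readings come from a simulation with constants of no real substance.

In a one-step world Z + Q → E takes Q and leaves X untouched, so E plus Q stays at half the charge of Q and X together; that is the bench rule for a resolution.

| flask | Q | X | Z | G | remark | time |
|---|---|---|---|---|---|---|
| north-east | 0.27 M | 0.27 M | 0.57 M | 0.19 mM | run made earlier |  |
| west | 0.42 M | 0.42 M | 0.57 M | 0.19 mM | run made earlier |  |
| east | 0.19 M | 0.19 M | 0.57 M | 0.38 mM | run made earlier |  |
| flask | 0.19 M | 0.19 M | 0.570 M | 0.19 mM |  | 20 min |

| run | time / min | E / % | Q / % | X / % |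
|---|---|---|---|---|
| north-east | 5.00 | 21.8 | 29.5 | 42.2 |
| north-east | 10.0 | 30.9 | 22.0 | 36.1 |
| north-east | 15.0 | 37.2 | 18.6 | 31.3 |
| north-east | 20.0 | 41.8 | 16.4 | 28.1 |
| west | 2.50 | 13.0 | 37.0 | 45.6 |
| west | 8.00 | 25.8 | 26.9 | 39.9 |
| west | 12.0 | 30.6 | 23.6 | 36.1 |
| west | 20.0 | 36.6 | 20.9 | 30.8 |
| east | 2.50 | 14.3 | 36.7 | 45.5 |
| east | 8.00 | 30.3 | 24.0 | 35.7 |
| east | 12.0 | 36.8 | 20.4 | 30.5 |
| east | 20.0 | 46.3 | 16.4 | 23.3 |

(scatter of a reading: 0.3 percentage points)

- Z is single-handed; Q and X are mirror images of each other, charged as a racemate, each of them at the stated concentration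
- the numbers in the tables scatter with a standard deviation of 0.3 percentage points
- candidate steps: Q + G <-> X + G; Z <-> D; Z + X -> J; 2 Z -> L; Z + Q -> E
- the handed part of Z does not stay in what it makes, so the products of the two hands are mirror images too

- how much E the flask holds at 20 min, in percent of the Q and X together charged
- how much Q the flask holds at 20 min, in percent of the Q and X together charged
- how much X the flask holds at 20 min, in percent of the Q and X together charged
- concentration of Z at 20 min, in M

1. The east run stands near the rule at 2.50 min, with E plus Q at 51.0%. At 20.0 min it reads 62.7%, more than half, so X is feeding Q over G.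

2. Two frequencies are read from east. Over its last stretch each fraction of Q becomes E at 0.0645 min⁻¹. The Q gained, divided by the mean gap between X and Q, gives a racemisation frequency of 0.0713 min⁻¹.

3. Racemisation frequency over E frequency we call the hand-over number H; control changes hands where it crosses one. East reads 1.10. Our flask has east's charges of Q, X and Z but half the G, so we keep east's E frequency and reckon H at 0.552, below one.

4. The north-east run reads a selectivity factor s of 4.42. The ratio r of Q to X holds still when racemisation closes the gap as fast as selection opens it: 1/r − r = (1 − 1/s)/H. East's number gives r = 0.708, and east reads 0.704 at 20.0 min, a reading that also went into that number. For our flask we commit to 0.521.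

5. The forecast reasons: “The flask is the east run with half the racemisation.” It gives E 43.7%, Q 14.3%, X 26.8% and Z 0.24 M, a ratio of 0.534.

6. The flask gives E 44.1%, Q 14.1%, X 26.0% and Z 0.132 M; Z is where it parts from the forecast, and the ratio is 0.542.

    Q + G ⇌ X + G, rate k1*[G]*[Q] forward; the back reaction follows from the equilibrium constant (k = 2.90 L mol⁻¹ s⁻¹)
    Z ⇌ D (K = 0.690, k = 0.0250 s⁻¹)
    Z + X → J (k = 0.00170 L mol⁻¹ s⁻¹)
    2 Z → L (k = 0.00110 L mol⁻¹ s⁻¹)
    Z + Q → E (k = 0.00690 L mol⁻¹ s⁻¹)

This flask is not at rest at 20 min. Left until 200 min, its Z goes from 23.2% to 3.35% of its charge. With the E frequency taken in proportion to Z, we reckon H there at 3.82, past the crossing, and the rule gives r = 0.904. The flask then holds Q over X at 0.909, with E up from 44.1% to 68.8%, and Q and X down to 2.98% and 3.28%.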